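Assumption: natural (R)-(−)-linalool is used at ≥98% ee (it caps the optical purity at C3′); primed locants number the C10 side chain outward from coumarin C3.

**Retrosynthetic overview**
1. Target 10 ⇒ 9: the outer (6′,7′) oxirane is made last by catalyst-controlled O-transfer to the only remaining trisubstituted alkene.
2. 9 ⇒ 7 + 8 (key disconnection): the C2′–O bond of the inner oxirane. The oxirane oxygen and C3′ (R) come from (R)-linalool; the C1′–C3 bond closes in the same Pd cycle.
3. 7 ⇒ 3 + 4: lactone C–O and C3=C4 by bromo-Wittig olefination/lactonisation.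
4. 3 ⇒ 1 + 2: the reverse-prenyl group by γ-selective allyl-Suzuki coupling.
5. Ring order: benzene (bought) → pyranone → inner 2′,3′-oxirane → outer 6′,7′-oxirane.

**Route**

Step 1
Reactants: 1 5-bromo-2,4-dihydroxybenzaldehyde; 2 prenylboronic acid pinacol ester (4,4,5,5-tetramethyl-2-(3-methylbut-2-en-1-yl)-1,3,2-dioxaborolane)
Product: 3 2,4-dihydroxy-5-(2-methylbut-3-en-2-yl)benzaldehyde
Conditions: 2 (1.5 equiv), Pd(OAc)2/γ-directing biarylphosphine (2/4 mol %), K3PO4 (3 equiv, aq), THF, 40 °C
Reagents that add atoms: none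
Why: γ-Selective allyl Suzuki–Miyaura coupling: prenyl transfer from boron with allylic transposition (SE2′) and fast C–C reductive elimination from the tertiary σ-allyl–Pd(aryl) complex put the quaternary 1,1-dimethylallyl carbon on C5, while the phenoxide-deactivated aldehyde resists allylboration; no stereocentre is formed.

Step 2
Reactants: 3 2,4-dihydroxy-5-(2-methylbut-3-en-2-yl)benzaldehyde; 4 ethyl 2-(triphenyl-λ5-phosphanylidene)acetate
Product: 7 3-bromo-7-hydroxy-6-(2-methylbut-3-en-2-yl)-2H-chromen-2-one, via bromo-ylide 5 (not isolated), via bromocinnamate ester 6 (not isolated)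
Conditions: 4 (1.2 equiv), NBS (1.2 equiv), CH2Cl2, −20 °C, 30 min; then 3, −20 → 40 °C; then i-Pr2NEt (0.2 equiv), toluene, 90 °C
Reagents that add atoms: N-bromosuccinimide (NBS), O=C1CCC(=O)N1Br
Why: One-pot ylide bromination–Wittig olefination–lactonisation: NBS is consumed by 4 before the alkene- and phenol-bearing aldehyde is added, bromo-ylide 5 olefinates 3, and the isomer of ester 6 with aryl cis to CO2Et (reached from the other isomer through the para-phenoxide/quinone-methide form during the amine–heat finish) closes the pyranone by acyl C–O bond formation with loss of ethanol; no stereocentre is formed.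

Step 3
Reactants: 7 3-bromo-7-hydroxy-6-(2-methylbut-3-en-2-yl)-2H-chromen-2-one; 8 (R)-(−)-linalool [(3R)-3,7-dimethylocta-1,6-dien-3-ol]
Product: 9 7-hydroxy-3-{[(2S,3R)-3-methyl-3-(4-methylpent-3-en-1-yl)oxiran-2-yl]methyl}-6-(2-methylbut-3-en-2-yl)-2H-chromen-2-one
Conditions: 8 (2.5 equiv), NaH (2.2 equiv), toluene–1,4-dioxane (1:1), rt; then 7, Pd2(dba)3 (2.5 mol %), (R,R)-TADDOL–P–NMe2 phosphoramidite (10 mol %), 80 °C; aq NH4Cl
Reagents that add atoms: none
Why: Proposed new method: a chiral-ligand-controlled, epoxide-forming alkoxy-alkenylation of a tertiary allylic alcohol, in which oxidative addition of the activated C3–Br bond of the 7-olate of 7 to Pd(0), bromide/alkoxide exchange with sodium (R)-linaloolate, syn-insertion of the vinyl group into the Pd–O bond and C(sp3)–C(sp2) reductive elimination form the C2′–O oxirane bond and the C1′–C3 bond in one cycle; C3′ (R) is carried over from linalool with no bond to it broken, C2′ (S, the cis "neryl-type" oxirane) is set in the oxypalladation by ligand-directed addition to the Si face of the vinyl group (the Me/CH2R pair on the carbinol gives little substrate bias), β-hydride elimination is disfavoured because it would give a methyleneoxirane, and the trisubstituted 6,7-alkene and the hindered 1,1-dimethylallyl vinyl group do not insert; the closest known reaction types are the Pd-catalysed alkene carboetherification of γ-hydroxyalkenes (enantioselective with TADDOL-type P-ligands for five-membered rings) and its three-membered-ring variant with tertiary allylic alcohols, strong alkoxide base and achiral ligands, which has not been shown with stereocontrol at the new oxirane CH or with a 3-bromocoumarin partner.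

Step 4
Reactants: 9 7-hydroxy-3-{[(2S,3R)-3-methyl-3-(4-methylpent-3-en-1-yl)oxiran-2-yl]methyl}-6-(2-methylbut-3-en-2-yl)-2H-chromen-2-one
Product: 10 3-{[(2S,3R)-3-{2-[(2R)-3,3-dimethyloxiran-2-yl]ethyl}-3-methyloxiran-2-yl]methyl}-7-hydroxy-6-(2-methylbut-3-en-2-yl)-2H-chromen-2-one (CNP0292491.1)
Conditions: Shi ketone (D-fructose-derived, 1.0 equiv), Oxone (1.5 equiv), NaHCO3 (5 equiv), Bu4NHSO4 (cat.), MeCN–DMM/aq Na2EDTA, pH 7–8, 0 °C
Reagents that add atoms: Oxone (active component potassium peroxymonosulfate), [K+].[O-]S(=O)(=O)OO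
Why: Shi asymmetric epoxidation: the chiral dioxirane transfers oxygen through a spiro transition state to the only remaining electron-rich trisubstituted alkene under catalyst control (the D-fructose ketone gives R at the CH carbon, so C6′ is R regardless of the remote oxirane), while the hindered monosubstituted vinyl group, the electron-poor C3=C4 bond and the un-ionised phenol at pH 7–8 are not oxidised.

**Compound list**
1 | 5-bromo-2,4-dihydroxybenzaldehyde | O=Cc1cc(Br)c(O)cc1O | starting material
2 | prenylboronic acid pinacol ester | CC(C)=CCB1OC(C)(C)C(C)(C)O1 | starting material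
3 | 2,4-dihydroxy-5-(2-methylbut-3-en-2-yl)benzaldehyde | C=CC(C)(C)c1cc(C=O)c(O)cc1O | intermediate
4 | ethyl 2-(triphenyl-λ5-phosphanylidene)acetate | CCOC(=O)C=P(c1ccccc1)(c1ccccc1)c1ccccc1 | starting material
5 | ethyl 2-bromo-2-(triphenyl-λ5-phosphanylidene)acetate | CCOC(=O)C(Br)=P(c1ccccc1)(c1ccccc1)c1ccccc1 | intermediate (not isolated)
6 | ethyl (2E)-2-bromo-3-[2,4-dihydroxy-5-(2-methylbut-3-en-2-yl)phenyl]prop-2-enoate | CCOC(=O)/C(Br)=C\c1cc(C(C)(C)C=C)c(O)cc1O | intermediate (not isolated)
7 | 3-bromo-7-hydroxy-6-(2-methylbut-3-en-2-yl)-2H-chromen-2-one | C=CC(C)(C)c1cc2cc(Br)c(=O)oc2cc1O | intermediate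
8 | (R)-(−)-linalool, (3R)-3,7-dimethylocta-1,6-dien-3-ol | C=C[C@](C)(O)CCC=C(C)C | starting material
9 | 7-hydroxy-3-{[(2S,3R)-3-methyl-3-(4-methylpent-3-en-1-yl)oxiran-2-yl]methyl}-6-(2-methylbut-3-en-2-yl)-2H-chromen-2-one | C=CC(C)(C)c1cc2cc(C[C@@H]3O[C@]3(C)CCC=C(C)C)c(=O)oc2cc1O | intermediate
10 | 3-{[(2S,3R)-3-{2-[(2R)-3,3-dimethyloxiran-2-yl]ethyl}-3-methyloxiran-2-yl]methyl}-7-hydroxy-6-(2-methylbut-3-en-2-yl)-2H-chromen-2-one | C=CC(C)(C)c1cc2cc(C[C@@H]3O[C@]3(C)CC[C@H]3OC3(C)C)c(=O)oc2cc1O | target

**Step count and risks**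
Total steps: 4. Longest linear sequence: 4 (1 → 3 → 7 → 9 → 10).

Three steps most likely to fail:

Step 3 (the proposed new step). Likely failures are Heck-type β-hydride elimination to the 3-(3-hydroxyalkenyl)coumarin, low or reversed cis/trans selectivity at C2′, and base damage to the 3-bromocoumarin. The ligand antipode is assigned only by analogy; the cis/trans outcome is read from the H2′/3′-CH3 NOE, and the (S,S)-ligand is the first control. The fallback uses known chemistry, sets out from aldehyde 3 and ylide 4, and comes back at target 10. Neryl acetate is epoxidised only at its distal alkene with the D-fructose Shi ketone (the allylic acetate deactivates the 2,3-alkene) to give (R)-6,7-epoxyneryl acetate F1. Methanolysis (K2CO3, MeOH) gives (R)-6,7-epoxynerol F2. MsCl/Et3N gives (R)-6,7-epoxyneryl mesylate F3, and LiBr in THF converts it to (R)-6,7-epoxyneryl bromide F4 with the Z-alkene kept. Alkylation of 4 with F4 in ethyl acetate gives the epoxyneryl phosphonium bromide F5, and aqueous NaOH liberates the substituted ylide F6. Wittig olefination of 3 with F6 in toluene at 100 °C gives the (E)-cinnamate ester F7. Irradiation at 365 nm isomerises and lactonises F7 to the 3-[(6R)-6,7-epoxyneryl]coumarin F8. Epoxidation of the remaining (Z)-2′,3′-alkene of F8 with the enantiomeric (L-sorbose-derived) Shi ketone installs the (2′S,3′R)-oxirane and gives 10.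

Step 1. Likely failures are an α/γ mixture (prenyl versus reverse prenyl), sluggish coupling of the electron-rich ortho-oxido aryl bromide, and allylboration of the aldehyde. The fallback reverses the polarity, sets out from 1 and comes back at 3. Pd-catalysed borylation of 1 with B2(OH)4 (KOAc, EtOH, 80 °C) gives (5-formyl-2,4-dihydroxyphenyl)boronic acid F9. A cationic Pd(II)-catalysed γ-selective allyl–aryl coupling of F9 with prenyl acetate (Pd(OAc)2/1,10-phenanthroline/AgSbF6, DCE, 60 °C) then gives 3: aryl insertion at the dimethyl-substituted alkene carbon is followed by β-acetoxy elimination.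

Step 2. The likely failure is that the Wittig reaction gives mainly the isomer with aryl cis to Br, which cannot lactonise and may not equilibrate thermally. The fallback sets out from 3 and comes back at 7. The olefination with 5 is run at room temperature without the amine–heat finish and ethyl (2Z)-2-bromo-3-[2,4-dihydroxy-5-(2-methylbut-3-en-2-yl)phenyl]prop-2-enoate F10 is isolated. Photochemical E/Z isomerisation of F10 (365 nm, MeCN) with spontaneous lactonisation then gives 7.

**Further compounds**
F1 | step 3 | [(2Z)-5-[(2R)-3,3-dimethyloxiran-2-yl]-3-methylpent-2-en-1-yl] acetate | CC(=O)OC/C=C(/C)CC[C@H]1OC1(C)C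
F2 | step 3 | (2Z)-5-[(2R)-3,3-dimethyloxiran-2-yl]-3-methylpent-2-en-1-ol | OC/C=C(/C)CC[C@H]1OC1(C)C
F3 | step 3 | [(2Z)-5-[(2R)-3,3-dimethyloxiran-2-yl]-3-methylpent-2-en-1-yl] methanesulfonate | CS(=O)(=O)OC/C=C(/C)CC[C@H]1OC1(C)C
F4 | step 3 | (3R)-3-[(3Z)-5-bromo-3-methylpent-3-en-1-yl]-2,2-dimethyloxirane | BrC/C=C(/C)CC[C@H]1OC1(C)C
F5 | step 3 | [(4Z)-7-[(2R)-3,3-dimethyloxiran-2-yl]-1-ethoxy-5-methyl-1-oxohept-4-en-2-yl]triphenylphosphonium bromide | CCOC(=O)C(C/C=C(/C)CC[C@H]1OC1(C)C)[P+](c1ccccc1)(c1ccccc1)c1ccccc1.[Br-]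
F6 | step 3 | ethyl (4Z)-7-[(2R)-3,3-dimethyloxiran-2-yl]-5-methyl-2-(triphenyl-λ5-phosphanylidene)hept-4-enoate | CCOC(=O)C(C/C=C(/C)CC[C@H]1OC1(C)C)=P(c1ccccc1)(c1ccccc1)c1ccccc1
F7 | step 3 | ethyl (2E,4Z)-2-{[2,4-dihydroxy-5-(2-methylbut-3-en-2-yl)phenyl]methylidene}-7-[(2R)-3,3-dimethyloxiran-2-yl]-5-methylhept-4-enoate | CCOC(=O)/C(C/C=C(/C)CC[C@H]1OC1(C)C)=C/c1cc(C(C)(C)C=C)c(O)cc1O
F8 | step 3 | 3-[(2Z)-5-[(2R)-3,3-dimethyloxiran-2-yl]-3-methylpent-2-en-1-yl]-7-hydroxy-6-(2-methylbut-3-en-2-yl)-2H-chromen-2-one | C=CC(C)(C)c1cc2cc(C/C=C(/C)CC[C@H]3OC3(C)C)c(=O)oc2cc1O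
F9 | step 1 | (5-formyl-2,4-dihydroxyphenyl)boronic acid | O=Cc1cc(B(O)O)c(O)cc1O
F10 | step 2 | ethyl (2Z)-2-bromo-3-[2,4-dihydroxy-5-(2-methylbut-3-en-2-yl)phenyl]prop-2-enoate | CCOC(=O)/C(Br)=C/c1cc(C(C)(C)C=C)c(O)cc1O
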